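The rate constants are not given, so start from what stays constant in a closed flask.

| flask | Q | L | remark | time |
|---|---|---|---|---|
| Wednesday's | 1.1 M | 0.55 M | the very flask that is asked about, followed so far |  |
| Tuesday's | 1.7 M | 0.55 M | run made earlier |  |
| flask | 1.1 M | 0.550 M |  | 4.0 h |

| run | time / min | Q / % | Z / % |
|---|---|---|---|
| Wednesday's | 4.00 | 58.5 | 3.5 |
| Wednesday's | 6.00 | 58.6 | 4.4 |
| Wednesday's | 10.0 | 58.9 | 4.6 |
| Wednesday's | 20.0 | 60.1 | 6.1 |
| Wednesday's | 30.0 | 61.3 | 6.0 |
| Wednesday's | 50.0 | 59.5 | 6.4 |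
| Tuesday's | 6.00 | 70.9 | 1.8 |
| Tuesday's | 20.0 | 72.6 | 1.9 |
| Tuesday's | 30.0 | 72.5 | 2.9 |
| Tuesday's | 50.0 | 71.5 | 2.8 |
| Tuesday's | 80.0 | 70.6 | 1.8 |
| Tuesday's | 90.0 | 71.4 | 2.8 |

(scatter of a reading: 0.5 percentage points)

* how much of the Q has reacted by 4.0 h
* how much Z there is at 4.0 h, in percent of the Q charged
* how much J there is at 4.0 h, in percent of the Q charged
* amount of Z if the flask were left three thousand times as long, in percent of the Q charged

- a species is counted by the Q in it: one D counts as two
- reactions considered so far: J + L <-> X + Z; Q + Z -> D; Q + L <-> X + J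

1. Look at Wednesday's run, which is the asked flask. From the first reading to the last, Z goes from 3.5% to 6.4%, a gain of 2.9 percentage points, yet Q goes from 58.5% to 59.5%, a change of 1 point. How can Z gain while Q, which Z is made from, does not fall?

2. Write the mass balance twice, in percent of the Q charged. For the forms of Q: [Q] + [J] + [Z] + [D] = Q charged. For the forms of L: [J] + 2[Z] + [D] + [L] = L charged.

3. Subtract the two, and J and D drop out: [Q] minus the excess of Q charged over L charged equals [L] + [Z]. Call this the spare. Wednesday's last reading puts it at 9.50%.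

4. Clear up the puzzle. Wednesday's first reading gives a spare of 8.50%, which differs from the last by 1 point, less than the gain in Z. So Z grows at the expense of free L, read as falling from 5.00% to 3.10% of the Q charged. The spare holds neither J nor D, so these readings of Q say little about either.

5. The forecast: 40.3% reacted, Z 5.8%, J 32.8% (27% to 35.5%), and Z 0.5% after the long wait. It notes that “Q is almost blind to D”.

6. The flask gives 42.9% reacted, Z 3.80%, J 23.9%, and Z 0% after the long wait, so J lies 8.9 points below the forecast.

    J + L ⇌ X + Z (K = 2.40, k = 0.290 L mol⁻¹ min⁻¹)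
    Q + Z → D (k = 0.0100 L mol⁻¹ min⁻¹)
    Q + L ⇌ X + J (K = 5.90, k = 1.80 L mol⁻¹ min⁻¹)

At 4.00 h the relaxation half-lives of Q + L ⇌ X + J, 0.484 min, and of J + L ⇌ X + Z, 0.0751 h, are both short against the time 4.0 h, and the first is shorter. In this flask D then stands at 15.2% and J at 23.9%, while Q at 57.1% puts the spare at 7.11%, where Wednesday's last reading, much earlier, gave 9.50%. In the neighbour charged with 0.44 M of Q, the spare is 49.6%, made up of Z at 23.6% and free L at 25.9% of the Q charged.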